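**Strategy**

The target is the propelargonidin trimer epiafzelechin-(4β→8)-epiafzelechin-(4β→8)-epiafzelechin; all three flavan units, the middle one included, are drawn from one benzylated (2R,3R) monomer. Everything rests on opening ring C of that unit at C2–C3: O1 is the phenolic oxygen of ring A and C2 a 4-oxybenzoyl carbon, so O1–C2 can pre-exist as an aryl ester ortho to an allyl group (C4, C3). One titanium-methylidene operation (ester methylenation, then ring-closing metathesis) forges C2=C3 and closes ring C; its precursor is 2-allyl-3,5-bis(benzyloxy)phenyl 4-(benzyloxy)benzoate. Asymmetric hydroboration, C3 inversion by oxidation/reduction, C4 activation and two 4β→8 couplings complete the route.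

Key step: step 4

Remark: the eight stereocentres of the target correspond to three (2R,3R)-2,3-cis flavan-3-ol units joined by two 4β (3,4-trans) C4→C8 bonds. 3,5-Bis(benzyloxy)phenol, 4-(benzyloxy)benzoyl chloride, the Tebbe reagent and IpcBH2 made from (+)-α-pinene are taken as available.

**Route**

Step 1
Reactants: 1 3,5-bis(benzyloxy)phenol
Product: 2 1-(allyloxy)-3,5-bis(benzyloxy)benzene
Conditions: allyl bromide, K2CO3, acetone, reflux
Reagents that add atoms: allyl bromide, C=CCBr
Why: Williamson O-allylation of the only free phenol under mild carbonate conditions; no stereocentre is involved.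

Step 2
Reactants: 2 1-(allyloxy)-3,5-bis(benzyloxy)benzene
Product: 4 2-allyl-3,5-bis(benzyloxy)phenol, via ortho-dienone 3 (not isolated)
Conditions: PhNEt2, 190 °C, sealed tube, argon
Reagents that add atoms: none
Why: aromatic Claisen rearrangement ([3,3]-sigmatropic shift) moves the allyl group to one of the two equivalent ortho positions and dienone 3 tautomerises back to the phenol, which places the future C4–C3 unit next to the future O1.

Step 3
Reactants: 4 2-allyl-3,5-bis(benzyloxy)phenol; 5 4-(benzyloxy)benzoyl chloride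
Product: 6 2-allyl-3,5-bis(benzyloxy)phenyl 4-(benzyloxy)benzoate
Conditions: Et3N, DMAP (cat.), CH2Cl2, 0 °C to rt
Reagents that add atoms: none
Why: DMAP-catalysed O-acylation of the phenol installs the O1–C2 bond at the ester oxidation level and brings in ring B.

Step 4
Reactants: 6 2-allyl-3,5-bis(benzyloxy)phenyl 4-(benzyloxy)benzoate
Product: 8 5,7-bis(benzyloxy)-2-[4-(benzyloxy)phenyl]-4H-chromene, via acyclic enol ether 7 (not isolated)
Conditions: Tebbe reagent Cp2Ti(μ-CH2)(μ-Cl)AlMe2 (4 equiv), pyridine (cat.), THF, 25 °C; then reflux; aq. NaOH quench, filtration through basic Al2O3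
Reagents that add atoms: none
Why: Cp2Ti=CH2, released from the Tebbe reagent, first methylenates the aryl ester carbonyl through an oxatitanacyclobutane to give the 1,1-disubstituted enol ether 7; on heating, a further titanium methylidene exchanges with the terminal allyl olefin (loss of ethylene) and the titanium alkylidene so formed closes onto the enol ether by [2+2] cycloaddition and cycloreversion, which creates the C2=C3 bond. The closest known reaction type is the tandem ester methylenation and ring-closing olefin metathesis of olefinic esters to cyclic enol ethers with Tebbe-type reagents, and the first stage is the standard Tebbe methylenation of aryl benzoates. The one ring closed is the six-membered pyran ring C, closed by ring-closing metathesis between the enol ether carbon C2 and the internal allyl carbon C3, which the ortho-disubstituted ring A holds within bonding distance. No stereocentre is formed; the step delivers the flat, prochiral C2=C3 enol ether on which step 5 sets C2 and C3 by reagent control. The selectivity needed is chemoselectivity: reaction at the single ester and at the monosubstituted allyl terminus without migration of the allyl double bond into conjugation and without hydrolysis of the acid-labile enol ether, secured by the inertness of benzyl ethers to titanium alkylidenes, by a trace of pyridine and by basic work-up.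

Step 5
Reactants: 8 5,7-bis(benzyloxy)-2-[4-(benzyloxy)phenyl]-4H-chromene
Product: 10 (2R,3S)-5,7-bis(benzyloxy)-2-[4-(benzyloxy)phenyl]chroman-3-ol, via alkylborane 9 (not isolated)
Conditions: IpcBH2 [from (+)-α-pinene], THF, −25 °C; then NaOH, H2O2, 0 °C to rt
Reagents that add atoms: hydrogen peroxide, OO (oxygen at C3); monoisopinocampheylborane, C[C@H]1[C@H](B)C[C@@H]2C[C@H]1C2(C)C (its boron and terpene group are carried only in 9)
Why: Brown asymmetric hydroboration adds H–B syn with boron at C3 (β to O1 and to the aryl group), so oxidation with retention should give the 2,3-trans alcohol; the reagent from (+)-α-pinene is chosen by analogy with 1-arylcycloalkenes to set C2 as R (the antipodal borane is the alternative should the sense prove opposite).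

Step 6
Reactants: 10 (2R,3S)-5,7-bis(benzyloxy)-2-[4-(benzyloxy)phenyl]chroman-3-ol
Product: 11 (2R)-5,7-bis(benzyloxy)-2-[4-(benzyloxy)phenyl]chroman-3-one
Conditions: Dess–Martin periodinane, wet CH2Cl2, rt
Reagents that add atoms: none
Why: Dess–Martin oxidation is fast and close to neutral, which should preserve the labile C2 stereocentre (α to the new ketone, benzylic and α-oxygenated).

Step 7
Reactants: 11 (2R)-5,7-bis(benzyloxy)-2-[4-(benzyloxy)phenyl]chroman-3-one
Product: 12 (2R,3R)-5,7-bis(benzyloxy)-2-[4-(benzyloxy)phenyl]chroman-3-ol (5,7,4'-tri-O-benzyl-epiafzelechin)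
Conditions: LiBH(s-Bu)3 (L-Selectride), LiBr, THF, −78 °C; then H2O
Reagents that add atoms: none
Why: substrate-controlled ketone reduction: the bulky hydride attacks C3 from the face opposite the equatorial C2 aryl group, giving the axial 3-OH cis to that aryl (3R).

Step 8
Reactants: 12 (2R,3R)-5,7-bis(benzyloxy)-2-[4-(benzyloxy)phenyl]chroman-3-ol
Product: 13 (2R,3R,4S)-5,7-bis(benzyloxy)-2-[4-(benzyloxy)phenyl]-4-(2-ethoxyethoxy)chroman-3-ol
Conditions: DDQ (2 equiv), 2-ethoxyethanol (excess), CH2Cl2, rt
Reagents that add atoms: 2-ethoxyethanol, CCOCCO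
Why: oxidative benzylic C–H etherification: DDQ abstracts hydride from C4, activated by the 5,7-dioxygenated ring A, and the alcohol traps the cation trans to the C2 aryl group (4β).

Step 9
Reactants: 13 (2R,3R,4S)-5,7-bis(benzyloxy)-2-[4-(benzyloxy)phenyl]-4-(2-ethoxyethoxy)chroman-3-ol; 12 (2R,3R)-5,7-bis(benzyloxy)-2-[4-(benzyloxy)phenyl]chroman-3-ol (fourfold excess)
Product: 14 hexa-O-benzyl epiafzelechin-(4β→8)-epiafzelechin
Conditions: Me3SiOTf (cat.), CH2Cl2, −78 °C; Et3N quench; excess 12 recovered
Reagents that add atoms: none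
Why: Friedel–Crafts alkylation: ionisation of the C4 ether gives a ring A-stabilised benzylic cation that C8 of 12 attacks anti to the C3 hydroxyl and C2 aryl, setting the 4β (3,4-trans) interflavan bond, while the excess of 12 suppresses self-condensation.

Step 10
Reactants: 13 (2R,3R,4S)-5,7-bis(benzyloxy)-2-[4-(benzyloxy)phenyl]-4-(2-ethoxyethoxy)chroman-3-ol; 14 hexa-O-benzyl epiafzelechin-(4β→8)-epiafzelechin (threefold excess)
Product: 15 nona-O-benzyl epiafzelechin-(4β→8)-epiafzelechin-(4β→8)-epiafzelechin
Conditions: Me3SiOTf (cat.), CH2Cl2, −78 °C; Et3N quench; excess 14 recovered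
Reagents that add atoms: none
Why: the same Friedel–Crafts alkylation, now at C8 of the upper unit of 14 (its only unsubstituted C8 and most accessible nucleophilic site), with attack on the β face of the cation from 13 setting the second 4β bond.

Step 11
Reactants: 15 nona-O-benzyl epiafzelechin-(4β→8)-epiafzelechin-(4β→8)-epiafzelechin
Product: 16 epiafzelechin-(4β→8)-epiafzelechin-(4β→8)-epiafzelechin (CNP0191553.1)
Conditions: H2 (1 atm), Pd(OH)2/C, THF/MeOH/H2O, rt
Reagents that add atoms: none
Why: neutral hydrogenolysis of the nine benzyl ethers should leave the acid-sensitive interflavan bonds and all eight stereocentres untouched.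

**Compound list**

1 | 3,5-bis(benzyloxy)phenol | Oc1cc(OCc2ccccc2)cc(OCc2ccccc2)c1 | starting material
2 | 1-(allyloxy)-3,5-bis(benzyloxy)benzene | C=CCOc1cc(OCc2ccccc2)cc(OCc2ccccc2)c1 | intermediate
3 | 6-allyl-3,5-bis(benzyloxy)cyclohexa-2,4-dien-1-one (ortho-dienone, transient, racemic) | C=CCC1C(=O)C=C(OCc2ccccc2)C=C1OCc1ccccc1 | intermediate (not isolated)
4 | 2-allyl-3,5-bis(benzyloxy)phenol | C=CCc1c(O)cc(OCc2ccccc2)cc1OCc1ccccc1 | intermediate
5 | 4-(benzyloxy)benzoyl chloride | O=C(Cl)c1ccc(OCc2ccccc2)cc1 | starting material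
6 | 2-allyl-3,5-bis(benzyloxy)phenyl 4-(benzyloxy)benzoate | C=CCc1c(OC(=O)c2ccc(OCc3ccccc3)cc2)cc(OCc2ccccc2)cc1OCc1ccccc1 | intermediate
7 | 2-allyl-1,5-bis(benzyloxy)-3-({1-[4-(benzyloxy)phenyl]ethenyl}oxy)benzene (acyclic enol ether) | C=CCc1c(OC(=C)c2ccc(OCc3ccccc3)cc2)cc(OCc2ccccc2)cc1OCc1ccccc1 | intermediate (not isolated)
8 | 5,7-bis(benzyloxy)-2-[4-(benzyloxy)phenyl]-4H-chromene (flav-2-ene) | C1(c2ccc(OCc3ccccc3)cc2)=CCc2c(OCc3ccccc3)cc(OCc3ccccc3)cc2O1 | intermediate
9 | [(2S)-2,3-trans-5,7-bis(benzyloxy)-2-[4-(benzyloxy)phenyl]chroman-3-yl](isopinocampheyl)borane, boron at C3 on the face opposite the C2 aryl | C[C@H]1[C@H](B[C@H]2Cc3c(OCc4ccccc4)cc(OCc4ccccc4)cc3O[C@@H]2c2ccc(OCc3ccccc3)cc2)C[C@@H]2C[C@H]1C2(C)C | intermediate (not isolated)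
10 | (2R,3S)-5,7-bis(benzyloxy)-2-[4-(benzyloxy)phenyl]chroman-3-ol (5,7,4'-tri-O-benzyl-afzelechin, 2,3-trans) | O[C@H]1Cc2c(OCc3ccccc3)cc(OCc3ccccc3)cc2O[C@@H]1c1ccc(OCc2ccccc2)cc1 | intermediate
11 | (2R)-5,7-bis(benzyloxy)-2-[4-(benzyloxy)phenyl]chroman-3-one | O=C1Cc2c(OCc3ccccc3)cc(OCc3ccccc3)cc2O[C@@H]1c1ccc(OCc2ccccc2)cc1 | intermediate
12 | (2R,3R)-5,7-bis(benzyloxy)-2-[4-(benzyloxy)phenyl]chroman-3-ol (5,7,4'-tri-O-benzyl-epiafzelechin, 2,3-cis) | O[C@@H]1Cc2c(OCc3ccccc3)cc(OCc3ccccc3)cc2O[C@@H]1c1ccc(OCc2ccccc2)cc1 | intermediate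
13 | (2R,3R,4S)-5,7-bis(benzyloxy)-2-[4-(benzyloxy)phenyl]-4-(2-ethoxyethoxy)chroman-3-ol (4β ether, 3,4-trans) | O[C@@H]1[C@@H](OCCOCC)c2c(OCc3ccccc3)cc(OCc3ccccc3)cc2O[C@@H]1c1ccc(OCc2ccccc2)cc1 | intermediate
14 | hexa-O-benzyl epiafzelechin-(4β→8)-epiafzelechin (both units 2R,3R; interflavan bond 3,4-trans; 5,7,4'-benzyl ethers on each unit, 3-OH free) | c1ccccc1COc1ccc([C@H]2Oc3c(c(OCc4ccccc4)cc(OCc4ccccc4)c3)[C@H](c3c(OCc4ccccc4)cc(OCc4ccccc4)c4c3O[C@H](c3ccc(OCc5ccccc5)cc3)[C@H](O)C4)[C@H]2O)cc1 | intermediate
15 | nona-O-benzyl epiafzelechin-(4β→8)-epiafzelechin-(4β→8)-epiafzelechin (all units 2R,3R; both interflavan bonds 3,4-trans; 3-OH groups free) | c1ccccc1COc1ccc([C@H]2Oc3c(c(OCc4ccccc4)cc(OCc4ccccc4)c3[C@H]3c4c(OCc5ccccc5)cc(OCc5ccccc5)cc4O[C@H](c4ccc(OCc5ccccc5)cc4)[C@@H]3O)[C@H](c3c(OCc4ccccc4)cc(OCc4ccccc4)c4c3O[C@H](c3ccc(OCc5ccccc5)cc3)[C@H](O)C4)[C@H]2O)cc1 | intermediate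
16 | epiafzelechin-(4β→8)-epiafzelechin-(4β→8)-epiafzelechin (CNP0191553.1) | Oc1ccc([C@H]2Oc3c(c(O)cc(O)c3[C@H]3c4c(O)cc(O)cc4O[C@H](c4ccc(O)cc4)[C@@H]3O)[C@H](c3c(O)cc(O)c4c3O[C@H](c3ccc(O)cc3)[C@H](O)C4)[C@H]2O)cc1 | target

**Step count and risks**

Total steps: 11. Longest linear sequence: 11 steps (1 to 16); compound 12 feeds steps 8 and 9, and compound 13 feeds steps 9 and 10.

Steps most likely to fail:

Step 4. The cascade may stall after methylenation, or the allyl double bond may migrate into conjugation before the titanium alkylidene engages the hindered 1,1-disubstituted enol ether. The fallback separates the two events and closes the ring with a ruthenium carbene instead of a titanium alkylidene. It sets out from 6: Cp2TiMe2 (toluene, 65 °C, dark) methylenates the ester and the acyclic enol ether 7 is isolated. Ring-closing metathesis with the second-generation Grubbs catalyst RuCl2(=CHPh)(PCy3)(H2IMes) (toluene, 80 °C, ethylene purged) then closes C2=C3 and comes back to the route at 8. This detour makes no compound outside the list (none, F0).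

Step 5. Facial selectivity of the chiral borane on a 2-aryl enol ether may be poor (low enantiomeric excess), and the β-aryloxy borane may undergo ring-opening β-elimination before oxidation. The fallback moves the enantio-determining event to a ketone reduction with dynamic kinetic resolution. It sets out from 8: hydroboration with BH3·THF and alkaline peroxide gives (±)-trans-5,7-bis(benzyloxy)-2-[4-(benzyloxy)phenyl]chroman-3-ol F1. Dess–Martin oxidation gives racemic 5,7-bis(benzyloxy)-2-[4-(benzyloxy)phenyl]chroman-3-one F2, whose C2–H (α to the ketone, benzylic, α-aryloxy) epimerises readily under amine base. Noyori asymmetric transfer hydrogenation with RuCl(p-cymene)(TsDPEN) in HCO2H/Et3N (whichever catalyst enantiomer leads to the 2R,3R series) should then reduce one rapidly equilibrating enantiomer to the cis alcohol. The fallback comes back to the route at 12 and bypasses 10 and 11.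

Step 10. Attack through the C6 positions of the dimer, or a further chain extension of the trimer, may erode regiocontrol and give products that are hard to separate. The fallback reverses the roles, so that the dimer is the electrophile and the monomer, in large excess, the nucleophile. It sets out from 14: DDQ and 2-ethoxyethanol in CH2Cl2 oxidise the only C4 methylene (that of the lower unit) to hexa-O-benzyl epiafzelechin-(4β→8)-[4β-(2-ethoxyethoxy)]epiafzelechin F3. Me3SiOTf-catalysed coupling of this dimeric electrophile with excess 12 (attack through C8) comes back to the route at 15.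

**Further compounds**

F0 | step 4 | none | none
F1 | step 5 | (±)-trans-5,7-bis(benzyloxy)-2-[4-(benzyloxy)phenyl]chroman-3-ol (racemate; the (2R,3S) enantiomer is written) | O[C@H]1Cc2c(OCc3ccccc3)cc(OCc3ccccc3)cc2O[C@@H]1c1ccc(OCc2ccccc2)cc1
F2 | step 5 | (±)-5,7-bis(benzyloxy)-2-[4-(benzyloxy)phenyl]chroman-3-one (racemic at C2) | O=C1Cc2c(OCc3ccccc3)cc(OCc3ccccc3)cc2OC1c1ccc(OCc2ccccc2)cc1
F3 | step 10 | hexa-O-benzyl epiafzelechin-(4β→8)-[4β-(2-ethoxyethoxy)]epiafzelechin (ether at C4 of the lower unit, trans to its 3-OH) | c1ccccc1COc1ccc([C@H]2Oc3c(c(OCc4ccccc4)cc(OCc4ccccc4)c3)[C@H](c3c(OCc4ccccc4)cc(OCc4ccccc4)c4c3O[C@H](c3ccc(OCc5ccccc5)cc3)[C@H](O)[C@H]4OCCOCC)[C@H]2O)cc1
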